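## The problem

Target 24 is an aryl ketone: C7 of a 6-hydroxy-4-methoxybenzofuran is bonded through the carbonyl group to C1 of a cyclohexene that carries a prenyl group at C2, a methyl group on the C3=C4 double bond and a phenyl group at C6. The three stereocentres C1, C2 and C6 are contiguous, with acyl and prenyl cis, acyl and phenyl trans, and absolute configuration (1R,2S,6R). C1 is the delicate centre, because it is α to the ketone and can epimerise once the carbonyl group exists. It should therefore be fixed early by a rigid relay and raised to the carbonyl oxidation level late, and C2 and C6 are best set relative to it, since the flat arene can control neither. Two trisubstituted alkenes arranged as a 1,5-diene, an electron-rich furan and a chelated phenol exclude hydrogenation, prolonged exposure to strong protic or Lewis acids, and hard bases once the ketone is present. On the arene the acyl group lies between the furan oxygen and the free hydroxyl group, with the methoxy group para, so the three oxygens of a phloroglucinol must be told apart. The enabling feature is the 1,4-relation of C1, which bears a carbonyl carbon, and C4, an sp2 carbon that can hold a temporary oxygen on the same face. Tied together they form the CO–O bridge of a 2-oxabicyclo[2.2.2]octenone whose other bridges are C2=C3 and the styrene-derived C5–C6 unit, and once the bridge is cut the C4 oxygen is allylic and on the correct face to pass a carbon substituent to C2.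

## Retrosynthesis

**24 from 23.** The O–CH3 bond at C6 is cut last. In 23 this methoxy group is the only one that can form a six-membered chelate with the ketone, so a chelating Lewis acid can tell it from the para methoxy group. The alternative of carrying a differently protected C6 oxygen would need a non-symmetric phloroglucinol from the start. The forward step must be fast at low temperature so that the alkenes are spared.

**23 from 16 and 20.** The C7–C(=O) bond is cut to aldehyde 16 and the aryllithium 21 derived from bromide 20, with carbinol 22 in between. Cutting on the other side of the carbonyl would require a C1 carbanion and lose the stereocentre, and a Friedel–Crafts acylation would expose the diene to acid and leave the site on the arene open. The cut divides the molecule into two fragments of similar size, and the forward addition must outrun enolisation of 16.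

**20 from 17.** The C7–Br bond, then the furan bond C3–C3a, then the O–CH2 bond are removed, giving 19, 18 and the symmetric phenol 17. Closing the furan on a symmetric ring allows only one benzofuran, and the oxygenation pattern is bought rather than made. What remains to be secured is bromination of 19 at C7 and not at C5 or on the furan.

**16 from 12.** The prenyl C=C bond is cut by a Wittig disconnection to aldehyde 13, which comes from ester 12. The C1 carbon is kept as a silyl-protected CH2OH (14, 15) until just before the fragment union, so that C1 is never α to a carbonyl group for more than two steps.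

**12 from 8 and 9.** The bond between C2 and its side-chain CH2 is cut in the Claisen sense. An allylic alcohol with oxygen on C4 and the double bond at C2=C3 (8), together with orthoester 9, delivers the acetate unit to C2 on the face of the oxygen and moves the alkene to C3=C4. An enolate alkylation at C2 would have no such facial control. The forward step must form the cis-1,2 relation next to the CH2OTBS group without ionising the allylic alcohol.

**8 from 6.** The silyl ether is removed and the single enantiomer 7 is traced to racemic diol 6. Resolution is placed here because 6 is the first intermediate with a handle (a primary alcohol beside a stereocentre) and no material has yet been invested in the side chain or the arene.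

**6 from 4.** The diol is the reduced form of the bridging lactone 5, and the bridgehead C–H of 5 is the reduced form of the C–Br bond of 4. Reduction to the alcohol level before the cage is opened prevents a C1 carbonyl from drawing the C2=C3 alkene into conjugation.

**4 from 2 and 3.** The bonds C1–C6 and C4–C5 (target numbering) are cut, a retro-Diels–Alder reaction to bromopyrone 2 and styrene 3. This single cut removes one ring, two skeletal bonds and all three stereocentres' relative configuration: C1 and C4 are tied by the bridge, and C6 follows from endo addition. It requires regio- and endo selectivity and a temperature below that of CO2 extrusion.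

**2 from 1.** The C5–CH3 bond is cut to the commercial dibromide 1. The forward coupling must distinguish the C5 from the C3 bromide.

## Roads not taken

**Alternative 1:** The cut is through the furan bonds C3–C3a and O1–C2, so the heterocycle is added last to a symmetric aryl ketone. The (2,6-dihydroxy-4-methoxyphenyl) ketone A3 would be mono-iodinated to A2. Sonogashira coupling with a silyl-capped acetylene (PdCl2(PPh3)2, CuI, Et3N) and 5-endo-dig attack of the neighbouring phenol would then give the 2-silylbenzofuran A1, which still has to lose silicon.
- Merits: the aryl part stays symmetric until late, so the aryl–carbonyl bond can be made from a readily available 2,4,6-trioxygenated aryl anion with no site question. The C6 hydroxyl group of the target is simply the phenol that is not used.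
- Weak points: iodination must stop at one of two equivalent positions and brings an electrophilic halogen into a molecule with two nucleophilic alkenes and phenols placed to trap iodonium ions. Three more steps are run on the complete skeleton with C1 epimerisable throughout. The idea also does not say how the cyclohexene is made.
- Comparison: on the arene side this road is better than the chosen one in two respects, since it needs neither the site-selective bromination of step 14 nor the Lewis-acid demethylation of step 17. The chosen plan sets against this that the whole heteroaromatic half is finished on inexpensive material, that only three steps follow the fragment union, and that no halogenating agent meets the diene.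

**Alternative 2:** The cut is the C3=C4 double bond. The open-chain triene ketone A5 would close under the second-generation Grubbs catalyst, with loss of ethylene, to A4, which is identical with 23. The stereotriad would be set beforehand in the open chain by an Ireland–Claisen rearrangement and an earlier asymmetric step.
- Merits: metathesis to a six-membered ring with a trisubstituted alkene is dependable, no tin is used, and the sequence could be enantioselective from the outset. Avoiding a resolution that discards half the material is a real advantage over the chosen plan.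
- Weak points: three contiguous centres must be controlled without a ring. The sigmatropic shift relates C1 to C2 through enolate and alkene geometry, but their relation to C6 rests on open-chain induction from a benzylic centre. A5 also contains the prenyl alkene, which can enter metathesis, and a ketone α-centre exposed to ruthenium hydrides. A4 still needs the final demethylation.
- Comparison: the chosen plan takes the relative configuration of all three centres from a cage and a suprafacial shift, with no open-chain stereocontrol, and pays for this with the resolution.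

**Alternative 3:** The cut is the C7–C7a bond of the benzene ring. The triketo ester A7 would undergo intramolecular Claisen condensation with Mg(OMe)2 in MeOH to the acylphloroglucinol A6.
- Merits: the arene is assembled from acetate-level units with all three oxygens in place and no aryl organometallic. The para hydroxyl group of A6, which is not hydrogen-bonded, could be methylated selectively.
- Weak points: A7 is a base-labile poly-β-carbonyl chain ending at the epimerisable C1, and aldol-type closure and pyrone formation compete with the wanted mode. After A6 the O-methylation and the whole furan annulation of Alternative 1 are still to come, which makes this the longest endgame. The stereotriad is not addressed.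
- Comparison: this road builds a ring that the chosen plan buys as 17. It is better only in avoiding the bromination site question, against which the chosen plan offers three simple steps to 20.

Key step: step 2

Assumption: a lipase that acetylates the unwanted enantiomer faster, and so furnishes the (1R,4R,5R)-diol 7, is the one used in step 5; if screening found only lipases that acetylate 7 faster, the monoacetate would be the wanted enantiomer and would be methanolysed (K2CO3, MeOH) to 7.

Racemic compounds 4, 5 and 6 are named and drawn as the enantiomer that is carried on.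

## Route

Step 1
Reactants: 1 3,5-dibromo-2H-pyran-2-one
Product: 2 3-bromo-5-methyl-2H-pyran-2-one
Conditions: Me4Sn (1.5 equiv), Pd(PPh3)4 (5 mol%), CuI (1 equiv), DMF, 50 °C
Reagents that add atoms: tetramethylstannane, C[Sn](C)(C)C
Why: Stille cross-coupling; for this dibromide the combination of CuI and DMF is known to direct aryl-, vinyl- and alkynylstannanes to the C5 bromide instead of C3, and the same site preference is counted on for methyl transfer. The C3 bromine, which polarises the diene for step 2, is kept.

Step 2
Reactants: 2 3-bromo-5-methyl-2H-pyran-2-one; 3 styrene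
Product: 4 rac-(1R,4S,8S)-4-bromo-6-methyl-8-phenyl-2-oxabicyclo[2.2.2]oct-5-en-3-one (endo adduct)
Conditions: 3 (4 equiv), BHT (cat.), PhMe, 100 °C, sealed tube
Reagents that add atoms: none
Why: A thermal Diels–Alder reaction of a 2-pyrone; the closest known type is the endo-selective addition of 3-bromo- and 3,5-dibromo-2-pyrones to styrenes that stops at the bicyclic lactone. The diene C3=C4–C5=C6 of the pyrone and the styrene double bond combine in a concerted, asynchronous, suprafacial [4+2] process in which the bond from the styrene CH2 to the electrophilic C6 of the pyrone runs ahead of the bond from the benzylic carbon to the bromine-bearing C3. The six-membered carbocycle is closed by this intermolecular cycloaddition across the two ends of the diene, and the CO–O unit of the pyrone is left as the third bridge of a bicyclo[2.2.2]octene. C1 and C4 of 4 are bridgeheads whose relative configuration is dictated by the bicycle, and C8 is set by the endo transition state, in which phenyl lies under the diene and ends anti to the lactone bridge. The step needs regio- and endo selectivity: the first should follow from the polarisation of the bromopyrone against styrene, whose terminal carbon is the nucleophilic one, and the second from secondary overlap of the aryl group with the diene and the steric cost of placing phenyl beside the CO–O bridge. The temperature is held at 100 °C, where such bromo lactones do not yet lose CO2, and a radical inhibitor restrains polymerisation of the excess styrene. The adduct is racemic, and any exo isomer should be separable by chromatography.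

Step 3
Reactants: 4 rac-(1R,4S,8S)-4-bromo-6-methyl-8-phenyl-2-oxabicyclo[2.2.2]oct-5-en-3-one
Product: 5 rac-(1R,4R,8R)-6-methyl-8-phenyl-2-oxabicyclo[2.2.2]oct-5-en-3-one
Conditions: Bu3SnH (1.2 equiv), AIBN (10 mol%), PhH, 80 °C
Reagents that add atoms: none
Why: Radical-chain hydrodebromination; the tertiary bromide next to the lactone carbonyl is abstracted readily, and the pyramidal bridgehead radical is held by the cage, so hydrogen can only arrive where bromine left (retention). The alkene is orthogonal to the radical and is not transposed.

Step 4
Reactants: 5 rac-(1R,4R,8R)-6-methyl-8-phenyl-2-oxabicyclo[2.2.2]oct-5-en-3-one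
Product: 6 rac-(1R,4R,5R)-4-(hydroxymethyl)-2-methyl-5-phenylcyclohex-2-en-1-ol
Conditions: LiAlH4 (1.5 equiv), THF, 0 °C to rt; aqueous work-up
Reagents that add atoms: none
Why: Hydride reduction of the lactone to the diol; no stereocentre is touched and the cis-1,4 relation of OH and CH2OH is inherited from the bridge. The carbonyl carbon is reduced now because, once the cage is open, the ring carbon next to it is allylic and a carbonyl group there would pull the double bond into conjugation.

Step 5
Reactants: 6 rac-(1R,4R,5R)-4-(hydroxymethyl)-2-methyl-5-phenylcyclohex-2-en-1-ol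
Product: 7 (1R,4R,5R)-4-(hydroxymethyl)-2-methyl-5-phenylcyclohex-2-en-1-ol (single enantiomer, recovered unreacted)
Conditions: lipase (identity fixed by a screen for one that leaves 7 unreacted), vinyl acetate, t-BuOMe, 30 °C, run past 50% conversion; chromatography
Reagents that add atoms: none
Why: Lipase-catalysed transesterification used as a kinetic resolution: the enzyme acetylates only the primary hydroxyl group and distinguishes the enantiomers through the adjacent ring stereocentre, which has a large CH(Ph) and a small vinylic CH neighbour. The wanted diol is the slow-reacting enantiomer, so its enantiomeric purity can be raised by letting the conversion pass one half before it is separated from the monoacetate.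

Step 6
Reactants: 7 (1R,4R,5R)-4-(hydroxymethyl)-2-methyl-5-phenylcyclohex-2-en-1-ol
Product: 8 (1R,4R,5R)-4-({[tert-butyl(dimethyl)silyl]oxy}methyl)-2-methyl-5-phenylcyclohex-2-en-1-ol
Conditions: TBSCl (1.05 equiv), imidazole, CH2Cl2, 0 °C
Reagents that add atoms: tert-butyl(chloro)dimethylsilane, CC(C)(C)[Si](C)(C)Cl
Why: Silyl ether formation; the primary hydroxyl group should react far faster than the secondary allylic one, which is flanked by the methyl-bearing alkene carbon.

Step 7
Reactants: 8 (1R,4R,5R)-4-({[tert-butyl(dimethyl)silyl]oxy}methyl)-2-methyl-5-phenylcyclohex-2-en-1-ol; 9 triethyl orthoacetate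
Product: 12 ethyl 2-[(1S,5R,6R)-6-({[tert-butyl(dimethyl)silyl]oxy}methyl)-2-methyl-5-phenylcyclohex-2-en-1-yl]acetate, via mixed orthoester 10 (not isolated), via ketene acetal 11 (not isolated)
Conditions: 9 (10 equiv), EtCO2H (5 mol%), 140 °C, EtOH distilled off
Reagents that add atoms: none
Why: Johnson–Claisen rearrangement: acid-catalysed exchange gives the mixed orthoester, loss of ethanol gives the ketene acetal, and a suprafacial [3,3] shift moves the two-carbon ester unit from the oxygen-bearing carbon to the far end of the allyl system on the same face. The new stereocentre should therefore be cis to the CH2OTBS carbon and trans to phenyl, and the double bond lands in its final place next to the methyl group. In the conformer with equatorial phenyl the carbinol C–O bond is pseudoaxial, as the shift requires.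

Step 8
Reactants: 12 ethyl 2-[(1S,5R,6R)-6-({[tert-butyl(dimethyl)silyl]oxy}methyl)-2-methyl-5-phenylcyclohex-2-en-1-yl]acetate
Product: 13 2-[(1S,5R,6R)-6-({[tert-butyl(dimethyl)silyl]oxy}methyl)-2-methyl-5-phenylcyclohex-2-en-1-yl]acetaldehyde
Conditions: i-Bu2AlH (1.1 equiv), CH2Cl2, −78 °C; MeOH, then aq. potassium sodium tartrate
Reagents that add atoms: none
Why: Partial reduction of the ester; at −78 °C the aluminium hemiacetal should persist until work-up and then release the aldehyde. The ring stereocentre is β to the new carbonyl group and is not at risk.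

Step 9
Reactants: 13 2-[(1S,5R,6R)-6-({[tert-butyl(dimethyl)silyl]oxy}methyl)-2-methyl-5-phenylcyclohex-2-en-1-yl]acetaldehyde
Product: 14 tert-butyl(dimethyl){[(1R,2S,6R)-3-methyl-2-(3-methylbut-2-en-1-yl)-6-phenylcyclohex-3-en-1-yl]methoxy}silane
Conditions: i-PrPPh3I (1.5 equiv), n-BuLi, THF, 0 °C; then 13, −78 °C to rt
Reagents that add atoms: isopropyltriphenylphosphonium iodide, CC(C)[P+](c1ccccc1)(c1ccccc1)c1ccccc1.[I-]
Why: Wittig olefination with the non-stabilised isopropylidene ylide; the ylide is symmetric, so no alkene geometry arises, and the prenyl group is complete.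

Step 10
Reactants: 14 tert-butyl(dimethyl){[(1R,2S,6R)-3-methyl-2-(3-methylbut-2-en-1-yl)-6-phenylcyclohex-3-en-1-yl]methoxy}silane
Product: 15 [(1R,2S,6R)-3-methyl-2-(3-methylbut-2-en-1-yl)-6-phenylcyclohex-3-en-1-yl]methanol
Conditions: Bu4NF, THF, 0 °C to rt
Reagents that add atoms: none
Why: Fluoride-induced cleavage of the silyl ether; nothing else in 14 responds to fluoride.

Step 11
Reactants: 15 [(1R,2S,6R)-3-methyl-2-(3-methylbut-2-en-1-yl)-6-phenylcyclohex-3-en-1-yl]methanol
Product: 16 (1R,2S,6R)-3-methyl-2-(3-methylbut-2-en-1-yl)-6-phenylcyclohex-3-ene-1-carbaldehyde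
Conditions: Dess–Martin periodinane, NaHCO3, CH2Cl2, 0 °C to rt; used at once
Reagents that add atoms: none
Why: Dess–Martin oxidation of the primary alcohol under buffered, non-basic conditions, which should leave the now α-positioned C1 stereocentre and both alkenes untouched.

Step 12
Reactants: 17 3,5-dimethoxyphenol
Product: 18 1-(2,2-diethoxyethoxy)-3,5-dimethoxybenzene
Conditions: BrCH2CH(OEt)2 (1.5 equiv), K2CO3, DMF, 120 °C
Reagents that add atoms: 2-bromo-1,1-diethoxyethane, CCOC(CBr)OCC
Why: Williamson ether synthesis, an SN2 displacement of bromide by the phenoxide; the β-dialkoxy bromide is sluggish and needs heat, and in a dipolar aprotic solvent O-alkylation should dominate.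

Step 13
Reactants: 18 1-(2,2-diethoxyethoxy)-3,5-dimethoxybenzene
Product: 19 4,6-dimethoxy-1-benzofuran
Conditions: Amberlyst 15, PhCl, 120 °C
Reagents that add atoms: none
Why: Acid-catalysed cyclodehydration: the acetal ionises to an oxocarbenium ion that attacks the ring ortho to the ether oxygen (intramolecular Friedel–Crafts alkylation), and loss of ethanol aromatises the furan. Both ortho positions of 18 are equivalent, so only one benzofuran can form.

Step 14
Reactants: 19 4,6-dimethoxy-1-benzofuran
Product: 20 7-bromo-4,6-dimethoxy-1-benzofuran
Conditions: NBS (1.0 equiv), MeCN, −20 to 0 °C, dark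
Reagents that add atoms: N-bromosuccinimide, O=C1CCC(=O)N1Br
Why: Electrophilic aromatic bromination; the benzene ring, activated by three oxygens, is far more nucleophilic than the furan double bond, and of its two free positions C7 (between the ring oxygen and one methoxy group) is less hindered than C5 (between two methoxy groups). The same preference for the position next to the ring heteroatom is known from halogenations of 5,7-dialkoxychromones and 4,6-dimethoxyindoles.

Step 15
Reactants: 20 7-bromo-4,6-dimethoxy-1-benzofuran; 16 (1R,2S,6R)-3-methyl-2-(3-methylbut-2-en-1-yl)-6-phenylcyclohex-3-ene-1-carbaldehyde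
Product: 22 (4,6-dimethoxy-1-benzofuran-7-yl)[(1R,2S,6R)-3-methyl-2-(3-methylbut-2-en-1-yl)-6-phenylcyclohex-3-en-1-yl]methanol (both carbinol epimers), via (4,6-dimethoxy-1-benzofuran-7-yl)lithium 21 (not isolated)
Conditions: 20 (1.3 equiv), n-BuLi (1.25 equiv), THF, −78 °C, 15 min; then 16, −78 to −40 °C; H2O
Reagents that add atoms: none
Why: Bromine–lithium exchange followed by 1,2-addition of the aryllithium to the aldehyde; at −78 °C exchange should be faster than deprotonation at C2 of the furan, and addition to the aldehyde faster than its enolisation. The carbinol centre forms as a mixture, which is of no consequence because step 16 removes it.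

Step 16
Reactants: 22 (4,6-dimethoxy-1-benzofuran-7-yl)[(1R,2S,6R)-3-methyl-2-(3-methylbut-2-en-1-yl)-6-phenylcyclohex-3-en-1-yl]methanol
Product: 23 (4,6-dimethoxy-1-benzofuran-7-yl)[(1R,2S,6R)-3-methyl-2-(3-methylbut-2-en-1-yl)-6-phenylcyclohex-3-en-1-yl]methanone
Conditions: Dess–Martin periodinane, NaHCO3, CH2Cl2, 0 °C to rt
Reagents that add atoms: none
Why: Dess–Martin oxidation of the benzylic secondary alcohol to the aryl ketone; the neutral, buffered medium should not epimerise C1.

Step 17
Reactants: 23 (4,6-dimethoxy-1-benzofuran-7-yl)[(1R,2S,6R)-3-methyl-2-(3-methylbut-2-en-1-yl)-6-phenylcyclohex-3-en-1-yl]methanone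
Product: 24 (6-hydroxy-4-methoxy-1-benzofuran-7-yl)[(1R,2S,6R)-3-methyl-2-(3-methylbut-2-en-1-yl)-6-phenylcyclohex-3-en-1-yl]methanone
Conditions: BCl3 (1 M in CH2Cl2, 1.5 equiv), CH2Cl2, −78 to −30 °C; then cold aq. NaHCO3
Reagents that add atoms: none
Why: Chelation-controlled ether cleavage: BCl3 bridges the ketone oxygen and the neighbouring 6-methoxy oxygen and chloride removes that methyl group by SN2, while the 4-methoxy group, para to the ketone, cannot chelate and should stay. The six-membered chelate makes the cleavage fast at low temperature, which is what should spare the two alkenes and the furan.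

## Compound list

1 | 3,5-dibromo-2H-pyran-2-one | O=C1OC=C(Br)C=C1Br | starting material
2 | 3-bromo-5-methyl-2H-pyran-2-one | O=C1OC=C(C)C=C1Br | intermediate
3 | styrene | C=Cc1ccccc1 | starting material
4 | rac-(1R,4S,8S)-4-bromo-6-methyl-8-phenyl-2-oxabicyclo[2.2.2]oct-5-en-3-one (endo, phenyl anti to the lactone bridge; racemic) | O=C1[C@]2(Br)C=C(C)[C@H](O1)C[C@H]2c1ccccc1 | intermediate
5 | rac-(1R,4R,8R)-6-methyl-8-phenyl-2-oxabicyclo[2.2.2]oct-5-en-3-one (racemic) | O=C1[C@@H]2C=C(C)[C@H](O1)C[C@H]2c1ccccc1 | intermediate
6 | rac-(1R,4R,5R)-4-(hydroxymethyl)-2-methyl-5-phenylcyclohex-2-en-1-ol (racemic) | OC[C@@H]1C=C(C)[C@H](O)C[C@H]1c1ccccc1 | intermediate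
7 | (1R,4R,5R)-4-(hydroxymethyl)-2-methyl-5-phenylcyclohex-2-en-1-ol (single enantiomer) | OC[C@@H]1C=C(C)[C@H](O)C[C@H]1c1ccccc1 | intermediate
8 | (1R,4R,5R)-4-({[tert-butyl(dimethyl)silyl]oxy}methyl)-2-methyl-5-phenylcyclohex-2-en-1-ol | CC(C)(C)[Si](C)(C)OC[C@@H]1C=C(C)[C@H](O)C[C@H]1c1ccccc1 | intermediate
9 | triethyl orthoacetate (1,1,1-triethoxyethane) | CC(OCC)(OCC)OCC | starting material
10 | tert-butyl{[(1R,4R,6R)-4-(1,1-diethoxyethoxy)-3-methyl-6-phenylcyclohex-2-en-1-yl]methoxy}dimethylsilane (mixed orthoester, not isolated) | CC(C)(C)[Si](C)(C)OC[C@@H]1C=C(C)[C@H](OC(C)(OCC)OCC)C[C@H]1c1ccccc1 | intermediate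
11 | tert-butyl({(1R,4R,6R)-4-[(1-ethoxyethenyl)oxy]-3-methyl-6-phenylcyclohex-2-en-1-yl}methoxy)dimethylsilane (ketene acetal, not isolated) | CC(C)(C)[Si](C)(C)OC[C@@H]1C=C(C)[C@H](OC(=C)OCC)C[C@H]1c1ccccc1 | intermediate
12 | ethyl 2-[(1S,5R,6R)-6-({[tert-butyl(dimethyl)silyl]oxy}methyl)-2-methyl-5-phenylcyclohex-2-en-1-yl]acetate | CC(C)(C)[Si](C)(C)OC[C@@H]1[C@H](CC(=O)OCC)C(C)=CC[C@H]1c1ccccc1 | intermediate
13 | 2-[(1S,5R,6R)-6-({[tert-butyl(dimethyl)silyl]oxy}methyl)-2-methyl-5-phenylcyclohex-2-en-1-yl]acetaldehyde | CC(C)(C)[Si](C)(C)OC[C@@H]1[C@H](CC=O)C(C)=CC[C@H]1c1ccccc1 | intermediate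
14 | tert-butyl(dimethyl){[(1R,2S,6R)-3-methyl-2-(3-methylbut-2-en-1-yl)-6-phenylcyclohex-3-en-1-yl]methoxy}silane | CC(C)(C)[Si](C)(C)OC[C@@H]1[C@H](CC=C(C)C)C(C)=CC[C@H]1c1ccccc1 | intermediate
15 | [(1R,2S,6R)-3-methyl-2-(3-methylbut-2-en-1-yl)-6-phenylcyclohex-3-en-1-yl]methanol | OC[C@@H]1[C@H](CC=C(C)C)C(C)=CC[C@H]1c1ccccc1 | intermediate
16 | (1R,2S,6R)-3-methyl-2-(3-methylbut-2-en-1-yl)-6-phenylcyclohex-3-ene-1-carbaldehyde | O=C[C@@H]1[C@H](CC=C(C)C)C(C)=CC[C@H]1c1ccccc1 | intermediate
17 | 3,5-dimethoxyphenol | COc1cc(O)cc(OC)c1 | starting material
18 | 1-(2,2-diethoxyethoxy)-3,5-dimethoxybenzene | CCOC(COc1cc(OC)cc(OC)c1)OCC | intermediate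
19 | 4,6-dimethoxy-1-benzofuran | COc1cc(OC)c2ccoc2c1 | intermediate
20 | 7-bromo-4,6-dimethoxy-1-benzofuran | COc1cc(OC)c2ccoc2c1Br | intermediate
21 | (4,6-dimethoxy-1-benzofuran-7-yl)lithium (not isolated) | [Li]c1c(OC)cc(OC)c2ccoc12 | intermediate
22 | (4,6-dimethoxy-1-benzofuran-7-yl)[(1R,2S,6R)-3-methyl-2-(3-methylbut-2-en-1-yl)-6-phenylcyclohex-3-en-1-yl]methanol (both carbinol epimers) | COc1cc(OC)c(C(O)[C@@H]2[C@H](CC=C(C)C)C(C)=CC[C@H]2c2ccccc2)c2occc12 | intermediate
23 | (4,6-dimethoxy-1-benzofuran-7-yl)[(1R,2S,6R)-3-methyl-2-(3-methylbut-2-en-1-yl)-6-phenylcyclohex-3-en-1-yl]methanone | COc1cc(OC)c(C(=O)[C@@H]2[C@H](CC=C(C)C)C(C)=CC[C@H]2c2ccccc2)c2occc12 | intermediate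
24 | (6-hydroxy-4-methoxy-1-benzofuran-7-yl)[(1R,2S,6R)-3-methyl-2-(3-methylbut-2-en-1-yl)-6-phenylcyclohex-3-en-1-yl]methanone | COc1cc(O)c(C(=O)[C@@H]2[C@H](CC=C(C)C)C(C)=CC[C@H]2c2ccccc2)c2occc12 | target

## Step count and least certain steps

Total: 17 steps. Longest linear sequence: 14 steps (steps 1–11 and 15–17); the arene branch (steps 12–14) joins at step 15.

**Step 2 (key step).** The methyl-substituted diene is less electron-poor than the dibromide on which this cycloaddition is best documented. Slow addition may then let styrene polymerisation, erosion of endo selectivity, or loss of CO2 at a higher temperature take over. The fallback keeps the cycloaddition but changes the order of events and sets out from 1 and 3. Heating them in toluene at 100 °C should give rac-(1R,4R,8S)-4,6-dibromo-8-phenyl-2-oxabicyclo[2.2.2]oct-5-en-3-one F1. One equivalent of Bu3SnH with AIBN should remove only the tertiary bridgehead bromine, whose C–Br bond is much weaker than the vinylic one, to give rac-(1R,4S,8R)-6-bromo-8-phenyl-2-oxabicyclo[2.2.2]oct-5-en-3-one F2. Negishi coupling of the vinylic bromide with MeZnCl (Pd(PPh3)4, THF, 50 °C) then introduces the methyl group and returns to the route at 5.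

**Step 1.** Site selectivity may be lost. The C5 preference is established for groups that transfer readily from tin, and a methyl group may instead couple at the C3 bromide or at both positions. The fallback removes the choice of site: it does not branch from a compound of the route but replaces 1 by commercial 5-bromo-2H-pyran-2-one F3 and rejoins at 2. Stille methylation of this single bromide (Me4Sn, Pd(PPh3)4, DMF) gives 5-methyl-2H-pyran-2-one F4. Bromine in CH2Cl2 followed by Et3N then brominates C3, the only free nucleophilic position, by addition–elimination to give 2.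

**Step 5.** The enzyme may discriminate the enantiomers poorly, because the stereocentre is one carbon away from the reacting oxygen, or it may also acylate the secondary hydroxyl group. The fallback is a resolution through covalent diastereomers and sets out from 6. Silylation as in step 6 gives the racemic silyl ether rac-(1R,4R,5R)-4-({[tert-butyl(dimethyl)silyl]oxy}methyl)-2-methyl-5-phenylcyclohex-2-en-1-ol F5. Steglich esterification with (2S)-2-methoxy-2-phenylacetic acid (DCC, DMAP) gives two diastereomeric esters that are separated by chromatography or crystallisation. The wanted one is (1R,4R,5R)-4-({[tert-butyl(dimethyl)silyl]oxy}methyl)-2-methyl-5-phenylcyclohex-2-en-1-yl (2S)-2-methoxy-2-phenylacetate F6, and methanolysis (K2CO3, MeOH) returns to the route at 8.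

**Step 7.** At 140 °C with acid the allylic C–O bond may ionise and eliminate to a diene, or the shift may be slow because the new bond is made next to the CH2OTBS-bearing carbon on the same face. The fallback uses an ester enolate shift at much lower temperature and sets out from 8. Acetylation (Ac2O, pyridine, DMAP) gives (1R,4R,5R)-4-({[tert-butyl(dimethyl)silyl]oxy}methyl)-2-methyl-5-phenylcyclohex-2-en-1-yl acetate F7. Ireland–Claisen rearrangement (LDA, TMSCl, THF, −78 °C to 60 °C, aqueous work-up) gives 2-[(1S,5R,6R)-6-({[tert-butyl(dimethyl)silyl]oxy}methyl)-2-methyl-5-phenylcyclohex-2-en-1-yl]acetic acid F8. Esterification (EtI, K2CO3, DMF) returns to the route at 12.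

**Step 14.** Bromination may go to C5 or to the furan ring, or may not stop at one bromine. The fallback fixes the halogen before the furan is closed and sets out from 17. Ortho-bromination directed by the free hydroxyl group (t-BuNH2, Br2, PhMe, −78 °C) gives 2-bromo-3,5-dimethoxyphenol F9, which is recognised by its unsymmetrical NMR spectrum. Alkylation as in step 12 gives 2-bromo-1-(2,2-diethoxyethoxy)-3,5-dimethoxybenzene F10. Cyclodehydration as in step 13 can then occur only at the one free ortho position and returns to the route at 20.

**Step 15.** Proton transfer may compete with addition: the hindered, α-branched aldehyde may be enolised, with loss of configuration at C1, or lithium may migrate to C2 of the benzofuran. The fallback makes the ketone by acylative cross-coupling and sets out from 16 and 21. Pinnick oxidation of 16 (NaClO2, NaH2PO4, 2-methylbut-2-ene, t-BuOH/H2O) gives (1R,2S,6R)-3-methyl-2-(3-methylbut-2-en-1-yl)-6-phenylcyclohex-3-ene-1-carboxylic acid F11. Thioesterification (EtSH, DCC, DMAP) gives S-ethyl (1R,2S,6R)-3-methyl-2-(3-methylbut-2-en-1-yl)-6-phenylcyclohex-3-ene-1-carbothioate F12. Transmetalation of 21 with ZnCl2 gives chloro(4,6-dimethoxy-1-benzofuran-7-yl)zinc F13. Fukuyama coupling of F12 with F13 (PdCl2(PPh3)2, THF, rt) returns to the route at 23, so that 22 and step 16 are bypassed.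

## Further compounds

F1 | step 2 | rac-(1R,4R,8S)-4,6-dibromo-8-phenyl-2-oxabicyclo[2.2.2]oct-5-en-3-one (endo; racemic) | O=C1[C@]2(Br)C=C(Br)[C@H](O1)C[C@H]2c1ccccc1
F2 | step 2 | rac-(1R,4S,8R)-6-bromo-8-phenyl-2-oxabicyclo[2.2.2]oct-5-en-3-one (racemic) | O=C1[C@@H]2C=C(Br)[C@H](O1)C[C@H]2c1ccccc1
F3 | step 1 | 5-bromo-2H-pyran-2-one | O=C1C=CC(Br)=CO1
F4 | step 1 | 5-methyl-2H-pyran-2-one | CC1=COC(=O)C=C1
F5 | step 5 | rac-(1R,4R,5R)-4-({[tert-butyl(dimethyl)silyl]oxy}methyl)-2-methyl-5-phenylcyclohex-2-en-1-ol (racemic) | CC(C)(C)[Si](C)(C)OC[C@@H]1C=C(C)[C@H](O)C[C@H]1c1ccccc1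
F6 | step 5 | (1R,4R,5R)-4-({[tert-butyl(dimethyl)silyl]oxy}methyl)-2-methyl-5-phenylcyclohex-2-en-1-yl (2S)-2-methoxy-2-phenylacetate | CC(C)(C)[Si](C)(C)OC[C@@H]1C=C(C)[C@H](OC(=O)[C@@H](OC)c2ccccc2)C[C@H]1c1ccccc1
F7 | step 7 | (1R,4R,5R)-4-({[tert-butyl(dimethyl)silyl]oxy}methyl)-2-methyl-5-phenylcyclohex-2-en-1-yl acetate | CC(C)(C)[Si](C)(C)OC[C@@H]1C=C(C)[C@H](OC(C)=O)C[C@H]1c1ccccc1
F8 | step 7 | 2-[(1S,5R,6R)-6-({[tert-butyl(dimethyl)silyl]oxy}methyl)-2-methyl-5-phenylcyclohex-2-en-1-yl]acetic acid | CC(C)(C)[Si](C)(C)OC[C@@H]1[C@H](CC(=O)O)C(C)=CC[C@H]1c1ccccc1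
F9 | step 14 | 2-bromo-3,5-dimethoxyphenol | COc1cc(O)c(Br)c(OC)c1
F10 | step 14 | 2-bromo-1-(2,2-diethoxyethoxy)-3,5-dimethoxybenzene | CCOC(COc1cc(OC)cc(OC)c1Br)OCC
F11 | step 15 | (1R,2S,6R)-3-methyl-2-(3-methylbut-2-en-1-yl)-6-phenylcyclohex-3-ene-1-carboxylic acid | OC(=O)[C@@H]1[C@H](CC=C(C)C)C(C)=CC[C@H]1c1ccccc1
F12 | step 15 | S-ethyl (1R,2S,6R)-3-methyl-2-(3-methylbut-2-en-1-yl)-6-phenylcyclohex-3-ene-1-carbothioate | CCSC(=O)[C@@H]1[C@H](CC=C(C)C)C(C)=CC[C@H]1c1ccccc1
F13 | step 15 | chloro(4,6-dimethoxy-1-benzofuran-7-yl)zinc | Cl[Zn]c1c(OC)cc(OC)c2ccoc12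
A1 | alternative 1 | [6-hydroxy-4-methoxy-2-(trimethylsilyl)-1-benzofuran-7-yl][(1R,2S,6R)-3-methyl-2-(3-methylbut-2-en-1-yl)-6-phenylcyclohex-3-en-1-yl]methanone | COc1cc(O)c(C(=O)[C@@H]2[C@H](CC=C(C)C)C(C)=CC[C@H]2c2ccccc2)c2oc([Si](C)(C)C)cc12
A2 | alternative 1 | (2,6-dihydroxy-3-iodo-4-methoxyphenyl)[(1R,2S,6R)-3-methyl-2-(3-methylbut-2-en-1-yl)-6-phenylcyclohex-3-en-1-yl]methanone | COc1cc(O)c(C(=O)[C@@H]2[C@H](CC=C(C)C)C(C)=CC[C@H]2c2ccccc2)c(O)c1I
A3 | alternative 1 | (2,6-dihydroxy-4-methoxyphenyl)[(1R,2S,6R)-3-methyl-2-(3-methylbut-2-en-1-yl)-6-phenylcyclohex-3-en-1-yl]methanone | COc1cc(O)c(C(=O)[C@@H]2[C@H](CC=C(C)C)C(C)=CC[C@H]2c2ccccc2)c(O)c1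
A4 | alternative 2 | (4,6-dimethoxy-1-benzofuran-7-yl)[(1R,2S,6R)-3-methyl-2-(3-methylbut-2-en-1-yl)-6-phenylcyclohex-3-en-1-yl]methanone (identical with 23) | COc1cc(OC)c(C(=O)[C@@H]2[C@H](CC=C(C)C)C(C)=CC[C@H]2c2ccccc2)c2occc12
A5 | alternative 2 | (2R,3S)-1-(4,6-dimethoxy-1-benzofuran-7-yl)-6-methyl-2-[(1R)-1-phenylbut-3-en-1-yl]-3-(prop-1-en-2-yl)hept-5-en-1-one | COc1cc(OC)c(C(=O)[C@H]([C@H](CC=C(C)C)C(C)=C)[C@@H](CC=C)c2ccccc2)c2occc12
A6 | alternative 3 | [(1R,2S,6R)-3-methyl-2-(3-methylbut-2-en-1-yl)-6-phenylcyclohex-3-en-1-yl](2,4,6-trihydroxyphenyl)methanone | Oc1cc(O)c(C(=O)[C@@H]2[C@H](CC=C(C)C)C(C)=CC[C@H]2c2ccccc2)c(O)c1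
A7 | alternative 3 | methyl 7-[(1R,2S,6R)-3-methyl-2-(3-methylbut-2-en-1-yl)-6-phenylcyclohex-3-en-1-yl]-3,5,7-trioxoheptanoate | COC(=O)CC(=O)CC(=O)CC(=O)[C@@H]1[C@H](CC=C(C)C)C(C)=CC[C@H]1c1ccccc1
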